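| flask | substrate | partner | free catalyst | time |
|---|---|---|---|---|
| teal | 0.500 M | 0.600 M | 0.0150 M |  |
| green | 0.500 M | 1.20 M | 0.0150 M |  |
| violet | 0.750 M | 0.600 M | 0.0150 M |  |
| ochre | 0.500 M | 0.600 M | 0.0450 M |  |
| grey | 1.00 M | 0.600 M | 0.0450 M | 23 min |

| teal run: time / min | teal run: [target] / M | green run: time / min | green run: [target] / M | violet run: time / min | violet run: [target] / M | ochre run: time / min | ochre run: [target] / M |
|---|---|---|---|---|---|---|---|
| 0.92 | 0.0562 | 0.92 | 0.0850 | 0.92 | 0.0780 | 0.92 | 0.1385 |
| 2.1 | 0.0885 | 2.1 | 0.1263 | 2.1 | 0.1231 | 2.1 | 0.2022 |
| 4.6 | 0.1186 | 4.6 | 0.1597 | 4.6 | 0.1742 | 4.6 | 0.2549 |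
| 10 | 0.1490 | 10 | 0.1869 | 10 | 0.2076 | 10 | 0.2800 |
| 23 | 0.1657 | 23 | 0.2038 | 23 | 0.2198 | 23 | 0.2938 |

(standard deviation of a reading: 0.002 M)

- Overall: substrate + partner -> target, with free catalyst as catalyst.
- Constant volume, constant temperature.
- An order is taken over about fifteen percent of the charge, up and down.

* the exponent of [partner] in the starting rate at the charge of the teal run (at the point where two percent of the substrate have become target)
* the exponent of [free catalyst] in the starting rate at the charge of the teal run (at the point where two percent of the substrate have become target)
* target in the grey run at 23 min, as a share of the substrate charged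

At early times the teal run climbs briskly, holding 0.0562 M of target at 0.92 min. Yet it reads 0.1657 M at 23 min, when the overall equation still counts 0.334 M of substrate and 0.434 M of partner. I suppose that the partner has a second road, running with the square of [partner], while target forms with [substrate] times [partner]. At fixed free catalyst, the split between the two roads should then follow substrate over partner.

Take the ochre run: its 0.2938 M of target, divided by the 0.306 M of partner not in target, gives 0.960. I call this ratio Θ, the partner odds: target at the last reading over partner of the charge not in target then. I treat the last reading as the stall, since ochre adds 0.0138 M after 10 min. The crossing is Θ = 1, where as much of the partner charge stands in target as outside it.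

Teal has Θ = 0.382. The green run, with twice the partner, has 0.205, half of teal's. The violet run, with 1.50 times the substrate, has 1.52 times teal's Θ.

The grey run looks like ochre, with the same partner and free catalyst, but it has twice the substrate. Its partner is the limiting reagent, 0.600 M against 1.00 M of substrate. Ochre's last reading gives a Θ just below the crossing. Doubling its Θ puts grey at 1.92, past the crossing, so I commit to 39.4 % of the substrate as target.

The forecast reads the stall differently: “the catalyst is dying”. It gives a partner order of 0.8, a free-catalyst order of 1 and 42 % for grey, a share higher than mine.

The simulation gives a partner order of 1.0, a free-catalyst order of 1.2 and 40.0 % for the grey run at 23 min.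

    2 free catalyst ⇌ catalyst dimer, settled at all times (1550 /M)
    catalyst dimer + substrate + partner → target + catalyst dimer (44.22 /M²/min)
    2 partner → lost reagent (0.6060 /M/min)
    target + partner → side product (0.09720 /M/min)

The grey run's Θ is 2.00, twice ochre's, so grey stands past the crossing, with 0.400 M of target from 0.600 M of partner. The conversion of partner into lost reagent keeps the grey run down at this share: the same run without that step reaches 54.3 %, which is 14 percentage points higher. Counted the same way, Θ in that run is 9.53.

(Readings and results are calculated on assumed constants; scatter was added.)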